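Which way of adding leaves the most D at 8.0 min: E fed slowly, E fed quickly, J fed slowly, or nothing fed?

| setting | south-east | north-east | east | eta | epsilon | beta | theta |
|---|---|---|---|---|---|---|---|
| E | 0.50 M | 0.50 M | 0.50 M | 0.50 M (fed, over 5.0 min) | 0.50 M (fed, over 30 s) | 0.50 M | 0.50 M |
| Z | 0.60 M | 0.60 M | 0.60 M | 0.600 M | 0.600 M | 0.600 M | 0.600 M |
| J | 0.45 M | 0.63 M | 0.99 M | 0.450 M | 0.450 M | 0.450 M (fed, over 5.0 min) | 0.450 M |
| remark | run made earlier | run made earlier | run made earlier | all else is in the flask from the start; the feed brings no volume worth counting | all else is in the flask from the start; the feed brings no volume worth counting | all else is in the flask from the start; the feed brings no volume worth counting | everything together at the start |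
| time |  |  |  | 8.0 min | 8.0 min | 8.0 min | 8.0 min |

* the best flask by amount of D, in percent of the E charged; "all alike" if 1.5 percentage points covers them all (eta / epsilon / beta / theta / all alike)
* amount of D at the end, in percent of the E charged, eta
* amount of D at the end, in percent of the E charged, epsilon
* amount of D at the end, in percent of the E charged, beta
* amount of D at the end, in percent of the E charged, theta

- south-east (time / min: D / %, E / %): 0.250: 5.8, 80.1; 0.667: 13.0, 55.8; 1.33: 19.5, 32.0; 2.00: 24.0, 18.5; 3.00: 31.0, 7.5; 4.00: 34.7, 2.2; 5.00: 36.2, 0.9
- north-east (time / min: D / %, E / %): 0.250: 4.6, 80.9; 0.667: 9.3, 55.6; 1.33: 14.2, 32.1; 2.00: 17.2, 17.7; 3.00: 20.4, 6.6; 4.00: 22.6, 3.2; 5.00: 22.8, 1.2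
- east (time / min: D / %, E / %): 0.250: 3.7, 80.5; 0.667: 6.0, 56.4; 1.33: 8.6, 32.7; 2.00: 9.8, 18.3; 3.00: 10.4, 8.1; 4.00: 9.3, 3.7; 5.00: 8.5, 2.0

(each reading ± 0.5 percentage points)

- the analysis behind the earlier runs scatters by 0.5 percentage points, standard deviation

I read the tables down their columns. E falls alike from run to run, 18.5%, 17.7% and 18.3% at 2.00 min, so I give it one rate constant, 0.844 /min, whatever J is. I call W the waste, the E lost but not found as D, and I count one J for each W.

In the south-east run, D is 29.4% of the E lost by 0.667 min. That selectivity fits an even split at a level of J that I call a, 0.187 M. Between 3.00 min and 4.00 min the share is 69.8%, so I take J to be below a by 3.00 min and count it as nil there. But W there is 0.307 M of the 0.45 M charged, so on this count 0.143 M of J, call it U, is not accounted for by W.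

Let kJ be J's own loss constant, with E playing no part in it: kJ times mean J times time equals U. The mean from J minus W at 1.33 min is 0.208 M, giving 0.229 /min. Going round once more, I take half of U off that mean, and kJ, J's own loss constant 0.349 /min, comes out.

In eta, about 0.383 M of E reacts during the feed. With mean J at half its charge, W is 0.209 M. Then J's own loss allows a mean of 0.138 M, and W becomes 0.163 M, so I commit to D near 67.5% for eta. Theta has the charges of the south-east run, so I take that run's 36.2% at 5.00 min for it, and I expect epsilon near it. I expect beta lowest: E's lifetime of 1.18 min is shorter than the 5.0 min of J's feed, so much of the J meets D already formed, and the east run shows D falling from 10.4% at 3.00 min to 8.5% at 5.00 min. I give beta no number.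

The forecast gives beta as best, with 36%, 35%, 62% and 35% for eta, epsilon, beta and theta, holding that “Feeding J keeps it low while E reacts”.

The best is eta at 57.0%, above epsilon 39.6%, beta 23.8% and theta 35.9%.

    Z + Q ⇌ D (K = 25.0 /M, k = 0.659 /M/s)
    J ⇌ L (K = 29.0, k = 0.00770 /s)
    E → Q (k = 0.0143 /s)
    J + Q → G (k = 1.78 /M/s)

Eta ends with G at 33.9% and Q at 7.29% beside its D. With kJ, eta's mean J of 0.134 M over 5.0 min gives 0.234 M lost by J's own road, and at the end of the feed L in eta stands at 0.291 M. Beta's mean J of 0.0298 M over the same time gives 0.0520 M, and at the end of its feed L in beta stands at 0.0666 M.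

(Readings and results are simulated with constants of no real substance; the scatter is artificial.)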